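By 8.00 min amber had turned 32.7% of its left-handed and right-handed substrate together, and red, with twice the substrate, had turned 34.2%, so in percent red kept level with amber.

common to all: free catalyst 0.10 mM; precatalyst 0.10 mM
- amber: left-handed substrate 0.10 M; right-handed substrate 0.10 M; solid reagent 0.10 M; run made earlier
- violet: left-handed substrate 0.10 M; right-handed substrate 0.10 M; solid reagent 0.40 M; run made earlier
- red: left-handed substrate 0.20 M; right-handed substrate 0.20 M; solid reagent 0.20 M; run made earlier
- flask: left-handed substrate 0.10 M; right-handed substrate 0.10 M; solid reagent 0.200 M; time 6.0 min

| run | time / min | left-handed product / % | right-handed product / % |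
|---|---|---|---|
| amber | 0.500 | 1.7 | 0 |
| amber | 1.33 | 2.4 | 2.2 |
| amber | 3.00 | 11.1 | 6.9 |
| amber | 8.00 | 24.8 | 7.9 |
| violet | 0.500 | 0 | 0 |
| violet | 1.33 | 5.5 | 1.6 |
| violet | 3.00 | 11.7 | 3.7 |
| violet | 8.00 | 28.0 | 11.0 |
| red | 0.833 | 1.5 | 0.4 |
| red | 2.50 | 8.4 | 4.0 |
| red | 5.00 | 16.1 | 7.0 |
| red | 8.00 | 25.2 | 9.0 |

(scatter of a reading: 1 percentage point)

- free catalyst is single-handed; left-handed substrate and right-handed substrate are mirror images of each other, charged as a racemate, each of them at the stated concentration
- solid reagent is a solid; its amount is given per volume of the solution
- at the start none of the solid reagent is in solution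
- an excess is the difference of the two amounts in percent of their sum
- an excess is below zero if the other one leads

1. left-handed product and right-handed product together, in percent of the left-handed substrate and right-handed substrate charged together, at 6.0 min
2. excess of left-handed product over right-handed product in the product at 6.0 min
3. whether the exchange between left-handed substrate and right-handed substrate keeps pace with the reaction: how far the product's excess at 6.0 min gets from its value without exchange to its value with instant exchange (above 80% keeps pace, below 20% hardly takes part, else lags behind)

So I treated the loss of substrate as pseudo-first-order. Violet reached 39.0%, and the mean of the 3 runs, 35.3%, gave a decay rate k of 0.0544 min⁻¹. That is a time constant τ of 18.4 min.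

I counted turnovers. The turnover frequency f, the substrate molecules turned per catalyst per minute at the start, came to 109 min⁻¹ for this flask's charge. Two things could slow it. Loss of substrate cut the pace by a factor of 0.721 at 6.0 min. Solid reagent mattered little: raising it by a factor of 4.00 from amber to violet raised k by a factor of 1.25, and the flask's 0.200 M lay between those charges. So I kept k and expected 557 turnovers by 6.0 min, not the 654 of an unslowed pace. In my reckoning that meant 27.9% reacted.

The forecast gave 28%, an excess of 45%, and exchange that keeps pace: “The flat or rising excess favours exchange keeping pace, though the discrimination is weak.”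

The flask gave 30.1% with an excess of 42.2%, which is 601 turnovers against my 557. The forecast parted on the exchange, which lags behind: it got 37% of the way, with racemization catalyst at 18.2% of the precatalyst charged at 6.00 min.

    partner + free catalyst + right-handed substrate → free catalyst + right-handed product (k = 8550 M⁻² min⁻¹)
    precatalyst → racemization catalyst (k = 0.0335 min⁻¹)
    partner → decomposed reagent (k = 0.0563 min⁻¹)
    solid reagent ⇌ partner, rate k4*(cs4 - [partner]) while solid is left; crystals form when [partner] > cs4 (solubility = 43.0 mM, k = 4.08 min⁻¹)
    partner + free catalyst + left-handed substrate → free catalyst + left-handed product (k = 23300 M⁻² min⁻¹)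
    left-handed substrate + racemization catalyst ⇌ right-handed substrate + racemization catalyst, rate k6*[racemization catalyst]*[left-handed substrate] forward; the back reaction follows from the equilibrium constant (k = 14300 M⁻¹ min⁻¹)

With 2.5 × 10⁻⁴ M of free catalyst in the neighbour flask, I held f per catalyst. The time constant then fell to 7.35 min, which gave 55.8% reacted at 6.0 min. The computed neighbour gave 55.9%.

The data are calculated with made-up constants, and the scatter is random.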